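# Synthesis plan for 3-[2,3-dihydroxy-4-methoxy-5-(2-methylbut-3-en-2-yl)phenyl]-7-hydroxy-4H-chromen-4-one (20)

## The problem

The target 20 is a 7-hydroxyisoflavone: a chromen-4-one (rings A and C) whose C3 carries a pentasubstituted ring B with free hydroxyls at C2' and C3', a methoxyl at C4' and a 1,1-dimethylallyl (2-methylbut-3-en-2-yl) group at C5'. It has no stereocentre, so nothing has to be controlled in space; the difficulty lies in regiochemistry and in the order of events. Ring B carries four contiguous substituents next to the C1'–C3 bond, one of three neighbouring oxygens must end up methylated, and the quaternary benzylic carbon at C5' can realistically be delivered only from the oxygen at C4' by a [3,3] shift. That tert-allyl group is the fragile element: strong Brønsted or Lewis acids protonate the electron-rich ring at C5' and release or shift the allyl cation, heat moves the group on when a free phenol and a free ortho or para position are at hand, and its vinyl group excludes hydrogenolysis, ozonolysis and late halonium chemistry. The catechol at C2'/C3' is oxidation-prone and has to stay masked until the last step by a group that leaves under mild conditions. Ring C requires the C3–C4 carbonyl junction and a one-carbon unit (C2) between O1 and C3. The enabling feature is ring A: a resorcinol with oxygens on C7 and C8a, an acyl group on C4a and hydrogens on C5, C6 and C8, which is the aldol folding pattern of a chain running from C5 to C3 in which carbonyl and methylene carbons alternate. The segment C5 to C8a with both oxygens can be stored as a 4-pyranone whose ring oxygen is the later O1 and whose carbonyl oxygen is the later 7-OH, so that ring A lacks only the C4a–C5 bond.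

## Retrosynthesis

**20 from 19.** The last cut is the pair of C–O bonds of the isopropylidene ketal on O2'/O3'. This ketal is preferred to open-chain ethers because it distinguishes the three oxygens of pyrogallol in one step and leaves exactly the C4' oxygen free. It should also tolerate organolithiums, palladium catalysis, 190 °C and methoxide. The forward step must be a hydrolysis mild enough for the tert-allyl group.

**19 from 17.** Ring C is opened at O1–C2 and C2–C3, which removes C2 as a one-carbon electrophile at the formate oxidation level and returns the 2-hydroxydeoxybenzoin 17. The neighbouring cut, a cross-coupling at C3 of a 3-halochromone, would need a ring B boron reagent and protection of the 7-OH. The deoxybenzoin closure instead uses the acidity of the benzylic CH2 and the free C8a hydroxyl that are already present. The forward reaction must not alkylate the 7-OH and must not need acid.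

**17 from 15 (key disconnection).** The C4a–C5 bond of ring A is cut. The precursor 15 is an isomer of 17 in which C5 to C8a form a 4-pyranone and C4a is the methylene between that ring and the C4 ketone. The classical neighbour, cutting C4–C4a by Friedel–Crafts acylation of a 1,3-dihydroxyarene with an arylacetic acid, needs hot Lewis acid, which the ketal and the tert-allyl group would not survive. The pyranone route asks only for methoxide. The forward reaction must open the pyranone at its unsubstituted carbon (C5) and reclose through carbon C4a instead of oxygen.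

**15 from 12 and 13.** The C4–C4a bond is cut between an acyl donor and the methyl carbon of 2-methyl-4H-pyran-4-one 13. Deprotonation of 13 gives the pyranone-stabilised carbanion 14, which reacts at the exocyclic carbon because only that restores the pyranone. The N-methoxy-N-methylamide 12 is chosen over ester 11 for two reasons: its benzylic protons are less acidic and less likely to quench 14, and its tetrahedral adduct persists until work-up. This is the convergent step: a C6 ring A precursor meets the complete ring B fragment.

**12 from 11 from 10.** The C3–C1' bond is cut by palladium-catalysed coupling of aryl bromide 10 with a zinc ester enolate, followed by ester-to-amide exchange. Homologating an aryl aldehyde would take three or four steps. The bromine is already in place because it serves first as a blocking group in the Claisen step.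

**10 from 9 from 7.** After removal of the O-methyl group, the C5'–C(quaternary) bond is traced to the prenyl ether 7 by an aromatic Claisen rearrangement. In 7 the oxygen at C4' has one free ortho position (C5'), an oxygen-bearing ortho carbon (C3') and a brominated para carbon (C1'). The allyl group can therefore come to rest only at C5', and the onward Cope shift to the para position is blocked.

**7 from 5 and 6, 5 from 3, 3 from 2, 2 from 1.** The ether is made from prenyl bromide 6 and the phenol liberated from silyl ether 5. Bromine is placed by directed metalation of 3 (through aryllithium 4) and not by electrophilic bromination of phenol 2. In 2 the positions para and ortho to the hydroxyl are each activated by two oxygens, so a mixture would be expected. In silyl ether 3 the only C–H ortho to an oxygen and not shielded by the bulky silyloxy group is the one that becomes C1'. This costs one extra step and makes the regiochemistry secure. Phenol 2 is the acetonide of pyrogallol 1.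

## Roads not taken

**Alternative 1:** The cut is C4–C4a, made last, with O1–C2 already in place as an aryl vinyl ether.
- Forward key step: the (Z)-acrylic acid A2, assembled from ester 11 by C-formylation and addition–elimination with 3-(methoxymethoxy)phenol A3, is activated by a perfluoroacyl anhydride or a strongly dehydrating acid. The mixed anhydride acylates the resorcinol ring para to its ether oxygen and gives isoflavone A1.
- Merits: ring A is bought as an intact arene, so no folding question arises, and the closure is intramolecular.
- Weak points: the medium is strongly acidic and meets the ketal, the methoxymethyl ether and the tert-allyl group on a ring B that is more electron-rich than the ring meant to react. Only the Z isomer of A2 can close. Acylation ortho to the ether oxygen would give the 5-oxygenated isomer.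
- Comparison: the step count is about equal, since both roads pass through 11. Alternative 1 is better in that ring A cannot misfold. The chosen plan sets against this that rings A and C are formed under basic or neutral conditions, so strong acid never meets the tert-allyl group, and that the substitution pattern of ring A is fixed by connectivity and not by the selectivity of an aromatic substitution.

**Alternative 2:** The cuts are C3–C4 and O1–C2, made in one operation.
- Forward key step: aldehyde A7 (from bromide 10) is converted into its morpholine enamine A5, which is C-acylated by 2,4-diacetoxybenzoyl chloride A6. Methanolysis of the acetates frees the phenoxide, which adds to the enaminone and expels the amine. The product A4 is identical with 19.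
- Merits: it is the most convergent road, ring A arrives at the right oxidation level, and two bonds form in one pot. It is probably one or two steps shorter than steps 7 to 11, and its closure is as well founded as step 11.
- Weak points: A7 is an electron-rich, enolisable arylacetaldehyde prone to self-condensation and autoxidation. The acylation liberates HCl next to the ketal and must favour carbon over nitrogen. Ring A needs two acetate groups and an acid chloride to be prepared.
- Comparison: in step economy and in precedent for the ring closure this road is at least equal and probably better. The chosen plan sets against it that its intermediates 11, 12, 15 and 17 are stable, isolable carbonyl compounds, that ring A never needs a protecting group, and that no acid chloride chemistry is run in the presence of the ketal.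

**Alternative 3:** The cuts are O1–C2 and C2–C3 on a ring A kept at the cyclohexenone level, with C4–C4a made beforehand by enolate acylation.
- Forward key step: the kinetic enolate of 3-ethoxycyclohex-2-en-1-one A10 is acylated with amide 12 to give diketone A9. An amide acetal then aminomethylenates the benzylic CH2, and the enol oxygen of the ring ketone adds and expels the amine, closing ring C to give A8. Dehydrogenation of C5–C6 and liberation of the C7 oxygen must follow.
- Merits: every C–C bond is made by routine enolate chemistry, the road shares 12, and no competing folding mode exists.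
- Weak points: aromatisation needs an oxidant at a stage that carries the electron-rich ring B and the vinyl group. After aromatisation the C7 oxygen is an ethyl ether that cannot be cleaved selectively beside the 4'-methyl ether, unless the enol ether is hydrolysed before the oxidation. The road is two or three steps longer.
- Comparison: the bond-forming steps are more predictable than step 10. The chosen plan sets against this that ring A is formed directly as a free resorcinol, by an isomerisation that needs no oxidant and no deprotection.

Key step: step 10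

## Route

Remark on the chemistry: 2-methyl-4H-pyran-4-one (13) is assumed to be purchased. Locants O1 to C8a and C1' to C6' are those of the isoflavone skeleton of 20 and are used for the corresponding atoms of all precursors.

Step 1
Reactants: 1 pyrogallol (benzene-1,2,3-triol)
Product: 2 2,2-dimethyl-1,3-benzodioxol-4-ol
Conditions: Me2C(OMe)2, p-TsOH·H2O (cat.), toluene, reflux, 4 Å MS (removal of MeOH)
Reagents that add atoms: 2,2-dimethoxypropane, COC(C)(C)OC
Why: Acid-catalysed transketalisation; only two vicinal hydroxyls can close the five-membered dioxole, so exactly one terminal hydroxyl (the later C4' oxygen) stays free.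

Step 2
Reactants: 2 2,2-dimethyl-1,3-benzodioxol-4-ol
Product: 3 [(2,2-dimethyl-1,3-benzodioxol-4-yl)oxy]tri(propan-2-yl)silane
Conditions: i-Pr3SiCl, imidazole, DMF, rt
Reagents that add atoms: chlorotri(propan-2-yl)silane, CC(C)[Si](Cl)(C(C)C)C(C)C
Why: Standard O-silylation of a phenol; the bulky silyl ether is not a directing group and shields the neighbouring C–H in the next step.

Step 3
Reactants: 3 [(2,2-dimethyl-1,3-benzodioxol-4-yl)oxy]tri(propan-2-yl)silane
Product: 5 [(7-bromo-2,2-dimethyl-1,3-benzodioxol-4-yl)oxy]tri(propan-2-yl)silane, via aryllithium 4 (not isolated)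
Conditions: s-BuLi, TMEDA, THF, −78 °C; then BrCl2CCCl2Br, −78 °C → rt
Reagents that add atoms: 1,2-dibromo-1,1,2,2-tetrachloroethane, BrC(Cl)(Cl)C(Cl)(Cl)Br
Why: Directed ortho-metalation; the dioxole oxygen directs lithiation to the only C–H that is ortho to an oxygen and not screened by the triisopropylsilyloxy group (the later C1'), and the aryllithium is brominated by halogen transfer.

Step 4
Reactants: 5 [(7-bromo-2,2-dimethyl-1,3-benzodioxol-4-yl)oxy]tri(propan-2-yl)silane; 6 prenyl bromide (1-bromo-3-methylbut-2-ene)
Product: 7 4-bromo-2,2-dimethyl-7-[(3-methylbut-2-en-1-yl)oxy]-1,3-benzodioxole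
Conditions: Bu4NF, THF, 0 °C; then 6, 0 °C → rt
Reagents that add atoms: none
Why: Fluoride desilylation gives the tetrabutylammonium phenoxide, which is O-alkylated in the same flask at the primary carbon of the allylic bromide (Williamson ether synthesis); a loosely paired phenoxide in a polar medium favours O- over C-alkylation.

Step 5
Reactants: 7 4-bromo-2,2-dimethyl-7-[(3-methylbut-2-en-1-yl)oxy]-1,3-benzodioxole
Product: 9 7-bromo-2,2-dimethyl-5-(2-methylbut-3-en-2-yl)-1,3-benzodioxol-4-ol, via ortho-dienone 8 (not isolated)
Conditions: PhNEt2, 190 °C, sealed tube, degassed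
Reagents that add atoms: none
Why: Aromatic Claisen rearrangement; the [3,3] shift delivers the inverted (1,1-dimethylallyl) group to the single free ortho carbon, the basic solvent speeds enolisation of the dienone, and the para bromine blocks the onward Cope shift.

Step 6
Reactants: 9 7-bromo-2,2-dimethyl-5-(2-methylbut-3-en-2-yl)-1,3-benzodioxol-4-ol
Product: 10 4-bromo-7-methoxy-2,2-dimethyl-6-(2-methylbut-3-en-2-yl)-1,3-benzodioxole
Conditions: MeI, K2CO3, DMF, 40 °C
Reagents that add atoms: iodomethane, CI
Why: Williamson methylation of the only free phenol; it fixes the 4'-methoxyl and removes the hydroxyl that could cyclise onto the vinyl group.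

Step 7
Reactants: 10 4-bromo-7-methoxy-2,2-dimethyl-6-(2-methylbut-3-en-2-yl)-1,3-benzodioxole
Product: 11 ethyl [7-methoxy-2,2-dimethyl-6-(2-methylbut-3-en-2-yl)-1,3-benzodioxol-4-yl]acetate
Conditions: BrZnCH2CO2Et (from BrCH2CO2Et, Zn, Me3SiCl cat.), Pd2(dba)3 (cat.), XPhos (cat.), THF, 65 °C
Reagents that add atoms: ethyl bromoacetate (used as its zinc enolate), CCOC(=O)CBr
Why: Negishi-type coupling of a Reformatsky reagent (α-arylation of an ester): oxidative addition of zerovalent palladium into the C–Br bond, transmetalation with the zinc enolate and reductive elimination; the neutral zinc reagent leaves ketal and alkene untouched, and the hindered vinyl group, meta to the bromide, cannot compete in a Heck pathway.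

Step 8
Reactants: 11 ethyl [7-methoxy-2,2-dimethyl-6-(2-methylbut-3-en-2-yl)-1,3-benzodioxol-4-yl]acetate
Product: 12 N-methoxy-2-[7-methoxy-2,2-dimethyl-6-(2-methylbut-3-en-2-yl)-1,3-benzodioxol-4-yl]-N-methylacetamide
Conditions: MeNH(OMe)·HCl, i-PrMgCl, THF, −20 → 0 °C
Reagents that add atoms: N,O-dimethylhydroxylamine hydrochloride, CNOC.Cl
Why: Direct aminolysis of the ethyl ester by the chloromagnesium amide formed in situ (Weinreb amide synthesis), which is more nucleophilic than basic and tolerates enolisable esters.

Step 9
Reactants: 12 N-methoxy-2-[7-methoxy-2,2-dimethyl-6-(2-methylbut-3-en-2-yl)-1,3-benzodioxol-4-yl]-N-methylacetamide; 13 2-methyl-4H-pyran-4-one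
Product: 15 2-{3-[7-methoxy-2,2-dimethyl-6-(2-methylbut-3-en-2-yl)-1,3-benzodioxol-4-yl]-2-oxopropyl}-4H-pyran-4-one, via lithiated pyranone 14 (not isolated)
Conditions: 13 (2.2 equiv), LiN(SiMe3)2 (2.2 equiv), THF, −78 °C; then 12 (1.0 equiv), −78 → −30 °C; aq. NH4Cl
Reagents that add atoms: none
Why: Lateral (vinylogous) deprotonation of the 2-methyl group by a non-nucleophilic amide base gives a dienolate that reacts at the exocyclic carbon because only this restores the pyranone; acylation by the Weinreb amide stops at the chelated tetrahedral adduct, and the excess of 14 covers any deprotonation of the acidic product.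

Step 10
Reactants: 15 2-{3-[7-methoxy-2,2-dimethyl-6-(2-methylbut-3-en-2-yl)-1,3-benzodioxol-4-yl]-2-oxopropyl}-4H-pyran-4-one
Product: 17 1-(2,4-dihydroxyphenyl)-2-[7-methoxy-2,2-dimethyl-6-(2-methylbut-3-en-2-yl)-1,3-benzodioxol-4-yl]ethan-1-one, via ring-opened methoxyenone 16 (not isolated)
Conditions: Mg(OMe)2 (4 equiv), anhydrous MeOH, 65 °C; then cold 1 M HCl to pH 5
Reagents that add atoms: none
Why: Methoxide adds to the unsubstituted pyranone carbon of 15 (the later C5) and the resulting 2-methoxy-2H-pyran opens to the magnesium enolate of 16, in which C5 is a neutral β-methoxy enone terminus and the former ring oxygen sits on C8a. The C4a carbanion, held between the C4 and C8a carbonyls as a magnesium β-diketonate, adds to C5 and methoxide is expelled (addition–elimination, 6-endo-trig, ring atoms C4a, C8a, C8, C7, C6, C5); the cyclohexadienone then enolises to the resorcinol, whose phenoxide is inert to methoxide, so all earlier equilibria should drain to 17. The closest known reaction type is the biomimetic pyranone-to-resorcinol ring transformation, the hydroxide- or methoxide-induced conversion of 2-(2-oxoalkyl)-6-methyl-4-pyranones into 2,4-dihydroxy-6-methylphenyl ketones by aldol folding of the unmasked polyketone; here the electrophile is a vinylogous ester carbon instead of a methyl ketone. No stereocentre is formed. The step needs closure from C4a to C5 and not from the benzylic C3 to C7 or from C6 to C4: C4a is flanked by two carbonyls and C3 by one, C7 is deactivated as part of the C8 enolate, and in anhydrous methoxide C6 remains a vinylic carbon of the enol ether and cannot become the nucleophile that a formyl enolate generated by hydroxide would be. Reclosure through the C8a oxygen only regenerates 15.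

Step 11
Reactants: 17 1-(2,4-dihydroxyphenyl)-2-[7-methoxy-2,2-dimethyl-6-(2-methylbut-3-en-2-yl)-1,3-benzodioxol-4-yl]ethan-1-one
Product: 19 7-hydroxy-3-[7-methoxy-2,2-dimethyl-6-(2-methylbut-3-en-2-yl)-1,3-benzodioxol-4-yl]-4H-chromen-4-one, via enaminone 18 (not isolated)
Conditions: Me2NCH(OMe)2 (3 equiv), THF, 60 °C
Reagents that add atoms: N,N-dimethylformamide dimethyl acetal, COC(OC)N(C)C
Why: Classical isoflavone synthesis from a 2-hydroxydeoxybenzoin: aminomethylenation of the benzylic CH2 gives the enaminone, the C8a hydroxyl adds to its β-carbon (6-endo-trig) and dimethylamine is lost; the moderate temperature is chosen to avoid O-methylation of the 7-OH by the reagent.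

Step 12
Reactants: 19 7-hydroxy-3-[7-methoxy-2,2-dimethyl-6-(2-methylbut-3-en-2-yl)-1,3-benzodioxol-4-yl]-4H-chromen-4-one
Product: 20 3-[2,3-dihydroxy-4-methoxy-5-(2-methylbut-3-en-2-yl)phenyl]-7-hydroxy-4H-chromen-4-one
Conditions: 3 M aq. HCl–MeOH (1:4), 60 °C, argon
Reagents that add atoms: none
Why: Acid-catalysed hydrolysis of the aryl isopropylidene ketal; dilute protic acid is of the strength under which 1,1-dimethylallyl groups flanked by a methoxyl are known to survive removal of acetal protecting groups, and no free hydroxyl is ortho to the allyl group to cyclise onto it.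

## Compound list

1 | pyrogallol (benzene-1,2,3-triol) | Oc1cccc(O)c1O | starting material
2 | 2,2-dimethyl-1,3-benzodioxol-4-ol | CC1(C)Oc2cccc(O)c2O1 | intermediate
3 | [(2,2-dimethyl-1,3-benzodioxol-4-yl)oxy]tri(propan-2-yl)silane | CC(C)[Si](Oc1cccc2OC(C)(C)Oc12)(C(C)C)C(C)C | intermediate
4 | (2,2-dimethyl-7-{[tri(propan-2-yl)silyl]oxy}-1,3-benzodioxol-4-yl)lithium | [Li]c1ccc(O[Si](C(C)C)(C(C)C)C(C)C)c2OC(C)(C)Oc12 | intermediate (not isolated)
5 | [(7-bromo-2,2-dimethyl-1,3-benzodioxol-4-yl)oxy]tri(propan-2-yl)silane | Brc1ccc(O[Si](C(C)C)(C(C)C)C(C)C)c2OC(C)(C)Oc12 | intermediate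
6 | prenyl bromide (1-bromo-3-methylbut-2-ene) | CC(C)=CCBr | starting material
7 | 4-bromo-2,2-dimethyl-7-[(3-methylbut-2-en-1-yl)oxy]-1,3-benzodioxole | Brc1ccc(OCC=C(C)C)c2OC(C)(C)Oc12 | intermediate
8 | 7-bromo-2,2-dimethyl-5-(2-methylbut-3-en-2-yl)-1,3-benzodioxol-4(5H)-one (transient, racemic) | O=C1C(C(C)(C)C=C)C=C(Br)C2=C1OC(C)(C)O2 | intermediate (not isolated)
9 | 7-bromo-2,2-dimethyl-5-(2-methylbut-3-en-2-yl)-1,3-benzodioxol-4-ol | Oc1c(C(C)(C)C=C)cc(Br)c2OC(C)(C)Oc12 | intermediate
10 | 4-bromo-7-methoxy-2,2-dimethyl-6-(2-methylbut-3-en-2-yl)-1,3-benzodioxole | COc1c(C(C)(C)C=C)cc(Br)c2OC(C)(C)Oc12 | intermediate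
11 | ethyl [7-methoxy-2,2-dimethyl-6-(2-methylbut-3-en-2-yl)-1,3-benzodioxol-4-yl]acetate | CCOC(=O)Cc1cc(C(C)(C)C=C)c(OC)c2OC(C)(C)Oc12 | intermediate
12 | N-methoxy-2-[7-methoxy-2,2-dimethyl-6-(2-methylbut-3-en-2-yl)-1,3-benzodioxol-4-yl]-N-methylacetamide | CON(C)C(=O)Cc1cc(C(C)(C)C=C)c(OC)c2OC(C)(C)Oc12 | intermediate
13 | 2-methyl-4H-pyran-4-one | Cc1cc(=O)cco1 | starting material
14 | [(4-oxo-4H-pyran-2-yl)methyl]lithium (lithium dienolate of 13) | [Li]Cc1cc(=O)cco1 | intermediate (not isolated)
15 | 2-{3-[7-methoxy-2,2-dimethyl-6-(2-methylbut-3-en-2-yl)-1,3-benzodioxol-4-yl]-2-oxopropyl}-4H-pyran-4-one | O=C(Cc1cc(=O)cco1)Cc1cc(C(C)(C)C=C)c(OC)c2OC(C)(C)Oc12 | intermediate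
16 | (7E)-8-methoxy-1-[7-methoxy-2,2-dimethyl-6-(2-methylbut-3-en-2-yl)-1,3-benzodioxol-4-yl]oct-7-ene-2,4,6-trione (present as its magnesium enolate; drawn in the triketo form) | CO/C=C/C(=O)CC(=O)CC(=O)Cc1cc(C(C)(C)C=C)c(OC)c2OC(C)(C)Oc12 | intermediate (not isolated)
17 | 1-(2,4-dihydroxyphenyl)-2-[7-methoxy-2,2-dimethyl-6-(2-methylbut-3-en-2-yl)-1,3-benzodioxol-4-yl]ethan-1-one | O=C(Cc1cc(C(C)(C)C=C)c(OC)c2OC(C)(C)Oc12)c1ccc(O)cc1O | intermediate
18 | 1-(2,4-dihydroxyphenyl)-3-(dimethylamino)-2-[7-methoxy-2,2-dimethyl-6-(2-methylbut-3-en-2-yl)-1,3-benzodioxol-4-yl]prop-2-en-1-one (push–pull alkene, geometry not fixed) | CN(C)C=C(C(=O)c1ccc(O)cc1O)c1cc(C(C)(C)C=C)c(OC)c2OC(C)(C)Oc12 | intermediate (not isolated)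
19 | 7-hydroxy-3-[7-methoxy-2,2-dimethyl-6-(2-methylbut-3-en-2-yl)-1,3-benzodioxol-4-yl]-4H-chromen-4-one | C=CC(C)(C)c1cc(-c3coc4cc(O)ccc4c3=O)c2OC(C)(C)Oc2c1OC | intermediate
20 | 3-[2,3-dihydroxy-4-methoxy-5-(2-methylbut-3-en-2-yl)phenyl]-7-hydroxy-4H-chromen-4-one (no stereocentre) | C=CC(C)(C)c1cc(-c2coc3cc(O)ccc3c2=O)c(O)c(O)c1OC | target

## Step count and risks

Total: 12 steps. Longest linear sequence: 12 steps (1 to 20); 13 enters at step 9 as a purchased compound.

**Step 10 (key step).** Three things may go wrong.
- The substrate is first deprotonated at C4a, and the resulting anion is a poorer acceptor, so opening of the pyranone by methoxide may be slow.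
- The opened polyketone may fragment by retro-Claisen attack of methoxide at C4 or C8a.
- The chain may fold the other way, from C3 to C7, if the C4a–C5 closure lags.

Fallback: leave the pyranone and make the same C4–C4a bond from a preformed ring A. Commercial 4-bromoresorcinol is allylated to 1-bromo-2,4-bis(prop-2-en-1-yloxy)benzene F1. Bromine–lithium exchange (n-BuLi, THF, −78 °C) gives [2,4-bis(prop-2-en-1-yloxy)phenyl]lithium F2, which is added to amide 12 to give 1-[2,4-bis(prop-2-en-1-yloxy)phenyl]-2-[7-methoxy-2,2-dimethyl-6-(2-methylbut-3-en-2-yl)-1,3-benzodioxol-4-yl]ethan-1-one F3. Both allyl ethers are then removed with Pd(PPh3)4 and morpholine, conditions that leave the ketal and the C-bound tert-allyl group alone, and the route is rejoined at 17.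

**Step 9.** Three things may go wrong.
- Proton transfer from the benzylic CH2 of 12 to 14 would give enolisation instead of acylation.
- 14 may add in conjugate fashion to the free C6 position of unreacted 13.
- The acidic product may quench 14.

Fallback: replace acylation by addition and oxidation. Amide 12 is reduced with i-Bu2AlH (THF, −78 °C) to [7-methoxy-2,2-dimethyl-6-(2-methylbut-3-en-2-yl)-1,3-benzodioxol-4-yl]acetaldehyde F4. The far more electrophilic aldehyde is added to 14 at −78 °C to give racemic 2-{2-hydroxy-3-[7-methoxy-2,2-dimethyl-6-(2-methylbut-3-en-2-yl)-1,3-benzodioxol-4-yl]propyl}-4H-pyran-4-one F5. Dess–Martin periodinane oxidises the alcohol and the route is rejoined at 15.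

**Step 5.** At 190 °C the freshly formed ortho tert-allyl phenol may react further in three ways.
- Abnormal Claisen isomerisation of the side chain.
- Addition of the phenol to the vinyl group, giving a dihydrobenzofuran.
- Ether cleavage with loss of isoprene.

Fallback: never expose the phenol. The rearrangement of 7 is run in butanoic anhydride with PhNEt2 at 185 °C, so that the phenol is acylated as it forms and isolated as 7-bromo-2,2-dimethyl-5-(2-methylbut-3-en-2-yl)-1,3-benzodioxol-4-yl butanoate F6. Methanolysis (K2CO3, MeOH, rt) then releases the phenol under conditions where it is stable, rejoining the route at 9.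

**Step 11.** Two things may go wrong.
- The acetal reagent may methylate the acidic 7-OH.
- The sequence may stop at enaminone 18.

Fallback: introduce C2 by a Claisen condensation that cannot alkylate. Ketone 17 is treated with ethyl formate and NaH (THF, 0 °C → rt), which formylates the benzylic carbon. The C8a hydroxyl closes onto the formyl group to give 2,7-dihydroxy-3-[7-methoxy-2,2-dimethyl-6-(2-methylbut-3-en-2-yl)-1,3-benzodioxol-4-yl]-2,3-dihydro-4H-chromen-4-one F7 as a mixture of diastereomers. Warm acetic acid dehydrates it, rejoining the route at 19.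

**Step 12.** Three things may go wrong.
- Protonation of ring B at C5' may cause loss or 1,3-shift of the tert-allyl cation before the ketal is fully cleaved.
- Ketal hydrolysis may be slow.
- The liberated catechol may oxidise in air.

Fallback: replace hydrolysis by anhydrous ketal exchange. Compound 19 is treated with propane-1,3-dithiol and BF3·OEt2 in CH2Cl2 at −20 → 0 °C, which transfers the isopropylidene group to sulfur at low temperature and gives 20 directly. No new compound lies on this path.

## Further compounds

F1 | step 10 | 1-bromo-2,4-bis(prop-2-en-1-yloxy)benzene | C=CCOc1ccc(Br)c(OCC=C)c1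
F2 | step 10 | [2,4-bis(prop-2-en-1-yloxy)phenyl]lithium | [Li]c1ccc(OCC=C)cc1OCC=C
F3 | step 10 | 1-[2,4-bis(prop-2-en-1-yloxy)phenyl]-2-[7-methoxy-2,2-dimethyl-6-(2-methylbut-3-en-2-yl)-1,3-benzodioxol-4-yl]ethan-1-one | C=CCOc1ccc(C(=O)Cc2cc(C(C)(C)C=C)c(OC)c3OC(C)(C)Oc23)c(OCC=C)c1
F4 | step 9 | [7-methoxy-2,2-dimethyl-6-(2-methylbut-3-en-2-yl)-1,3-benzodioxol-4-yl]acetaldehyde | O=CCc1cc(C(C)(C)C=C)c(OC)c2OC(C)(C)Oc12
F5 | step 9 | 2-{2-hydroxy-3-[7-methoxy-2,2-dimethyl-6-(2-methylbut-3-en-2-yl)-1,3-benzodioxol-4-yl]propyl}-4H-pyran-4-one (racemic) | OC(Cc1cc(=O)cco1)Cc1cc(C(C)(C)C=C)c(OC)c2OC(C)(C)Oc12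
F6 | step 5 | 7-bromo-2,2-dimethyl-5-(2-methylbut-3-en-2-yl)-1,3-benzodioxol-4-yl butanoate | CCCC(=O)Oc1c(C(C)(C)C=C)cc(Br)c2OC(C)(C)Oc12
F7 | step 11 | 2,7-dihydroxy-3-[7-methoxy-2,2-dimethyl-6-(2-methylbut-3-en-2-yl)-1,3-benzodioxol-4-yl]-2,3-dihydro-4H-chromen-4-one (mixture of diastereomers) | OC1Oc2cc(O)ccc2C(=O)C1c1cc(C(C)(C)C=C)c(OC)c2OC(C)(C)Oc12
F0 | step 12 | none | none
A1 | alternative 1 | 7-(methoxymethoxy)-3-[7-methoxy-2,2-dimethyl-6-(2-methylbut-3-en-2-yl)-1,3-benzodioxol-4-yl]-4H-chromen-4-one | C=CC(C)(C)c1cc(-c3coc4cc(OCOC)ccc4c3=O)c2OC(C)(C)Oc2c1OC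
A2 | alternative 1 | (2Z)-2-[7-methoxy-2,2-dimethyl-6-(2-methylbut-3-en-2-yl)-1,3-benzodioxol-4-yl]-3-[3-(methoxymethoxy)phenoxy]prop-2-enoic acid | OC(=O)/C(=C\Oc1cccc(OCOC)c1)c1cc(C(C)(C)C=C)c(OC)c2OC(C)(C)Oc12
A3 | alternative 1 | 3-(methoxymethoxy)phenol | COCOc1cccc(O)c1
A4 | alternative 2 | 7-hydroxy-3-[7-methoxy-2,2-dimethyl-6-(2-methylbut-3-en-2-yl)-1,3-benzodioxol-4-yl]-4H-chromen-4-one (identical with 19) | C=CC(C)(C)c1cc(-c3coc4cc(O)ccc4c3=O)c2OC(C)(C)Oc2c1OC
A5 | alternative 2 | 4-{(E)-2-[7-methoxy-2,2-dimethyl-6-(2-methylbut-3-en-2-yl)-1,3-benzodioxol-4-yl]ethenyl}morpholine | O1CCN(CC1)/C=C/c1cc(C(C)(C)C=C)c(OC)c2OC(C)(C)Oc12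
A6 | alternative 2 | 2,4-diacetoxybenzoyl chloride | CC(=O)Oc1ccc(C(Cl)=O)c(OC(C)=O)c1
A7 | alternative 2 | [7-methoxy-2,2-dimethyl-6-(2-methylbut-3-en-2-yl)-1,3-benzodioxol-4-yl]acetaldehyde | O=CCc1cc(C(C)(C)C=C)c(OC)c2OC(C)(C)Oc12
A8 | alternative 3 | 7-ethoxy-3-[7-methoxy-2,2-dimethyl-6-(2-methylbut-3-en-2-yl)-1,3-benzodioxol-4-yl]-5,6-dihydro-4H-chromen-4-one | CCOC1=CC2=C(CC1)C(=O)C(=CO2)c1cc(C(C)(C)C=C)c(OC)c2OC(C)(C)Oc12
A9 | alternative 3 | 3-ethoxy-6-{[7-methoxy-2,2-dimethyl-6-(2-methylbut-3-en-2-yl)-1,3-benzodioxol-4-yl]acetyl}cyclohex-2-en-1-one (racemic, largely enolised) | CCOC1=CC(=O)C(CC1)C(=O)Cc1cc(C(C)(C)C=C)c(OC)c2OC(C)(C)Oc12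
A10 | alternative 3 | 3-ethoxycyclohex-2-en-1-one | CCOC1=CC(=O)CCC1
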